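**Plan**

1. Retrosynthet cuts, in order: the four O–benzyl bonds; in unit 2 (the isorhamnetin half: benzo ring D, pyranone ring F, aryl ring E) the bonds C4a–C4, C3–C4 and O1–C2 of ring F; the aryl–CO bond of the benzyloxymethyl ketone on ring E; in unit 1 (the rhamnetin half: benzo ring A, pyranone ring C, aryl ring B) O1–C2 and C2–C3 of ring C; last the diaryl ether bond between the ring E oxygen and C4' of ring B.
2. Feature used: C4 of unit 2 is a ketone carbon bonded to C4a of the phloroglucinol-derived ring D and to C3, which bears oxygen. C4 can therefore enter as CO between an aryl iodide of ring D and the enolate carbon of an α-benzyloxy aryl ketone (C3 with its oxygen, C2 with ring E); an ortho oxygen of ring D then closes O1–C2.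
3. Forward order: diaryl ether by SNAr, ring C by Claisen–Schmidt condensation and Algar–Flynn–Oyamada cyclisation, benzylation, bromide to stannane to benzyloxymethyl ketone, ring F by carbonylative coupling and acid cyclodehydration, hydrogenolysis.
4. Rings A, B, E and D are bought as benzene derivatives. Ring D is used as the symmetric 2-iodo-1,3,5-tris(methoxymethoxy)benzene, so the position of iodine and the direction of ring closure raise no regiochemical question.
5. Stereochemistry: the target has no stereocentre; the E-chalcone and the racemic aldol, dihydroflavonol and diketone intermediates are transient.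

Key step: step 10

Assumption: the target is read as the achiral 4'-O-4' diaryl ether of rhamnetin and isorhamnetin, and compounds 1, 5, 6, 8, 16 and 18 are taken as purchasable.

**Route**

Step 1
Reactants: 1 phloroglucinol (benzene-1,3,5-triol)
Product: 2 1,3,5-tris(methoxymethoxy)benzene
Conditions: NaH (3.6 equiv), MOMCl (3.6 equiv), DMF, 0 °C to rt
Reagents that add atoms: chloromethyl methyl ether (MOMCl), COCCl
Why: Williamson-type O-alkylation (MOM protection): the sodium phenoxides react at oxygen with the hard chloromethyl ether, and the threefold symmetry of 1 means that full protection gives a single product.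

Step 2
Reactants: 2 1,3,5-tris(methoxymethoxy)benzene
Product: 4 2-iodo-1,3,5-tris(methoxymethoxy)benzene, via aryllithium 3 (not isolated)
Conditions: n-BuLi (1.1 equiv), THF, 0 °C; then I2, THF, −78 °C to rt
Reagents that add atoms: iodine, II
Why: directed ortho-metalation followed by iodinolysis: every ring hydrogen of 2 lies between two coordinating MOM ethers and the three positions are equivalent, so lithiation can give only 3 and the place of iodine in 4 is fixed.

Step 3
Reactants: 5 4-bromo-2-methoxyphenol; 6 3-(benzyloxy)-4-fluorobenzaldehyde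
Product: 7 3-(benzyloxy)-4-(4-bromo-2-methoxyphenoxy)benzaldehyde
Conditions: K2CO3 (2 equiv), DMSO, 110 °C
Reagents that add atoms: none
Why: nucleophilic aromatic substitution (SNAr through a Meisenheimer adduct): the fluoride of 6 is para to the formyl group and is displaced by the potassium phenoxide of 5, while the unactivated aryl bromide of 5 stays untouched.

Step 4
Reactants: 8 1-(2,6-dihydroxy-4-methoxyphenyl)ethan-1-one
Product: 9 1-[2-(benzyloxy)-6-hydroxy-4-methoxyphenyl]ethan-1-one
Conditions: BnBr (1.05 equiv), K2CO3 (1.1 equiv), acetone, reflux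
Reagents that add atoms: benzyl bromide, BrCc1ccccc1
Why: Williamson mono-O-benzylation: the two hydroxyls of 8 are equivalent, and after the first alkylation the remaining one is held in a hydrogen bond to the ketone and is far less nucleophilic, so one equivalent of benzyl bromide should stop at 9.

Step 5
Reactants: 9 1-[2-(benzyloxy)-6-hydroxy-4-methoxyphenyl]ethan-1-one; 7 3-(benzyloxy)-4-(4-bromo-2-methoxyphenoxy)benzaldehyde
Product: 11 (E)-1-[2-(benzyloxy)-6-hydroxy-4-methoxyphenyl]-3-[3-(benzyloxy)-4-(4-bromo-2-methoxyphenoxy)phenyl]prop-2-en-1-one, via aldol adduct 10 (not isolated)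
Conditions: KOH (50% aq), EtOH, rt
Reagents that add atoms: none
Why: Claisen–Schmidt condensation (crossed aldol, then base-induced β-elimination of water from 10): 7 cannot enolise, the methyl ketone of 9 is the only enolisable partner, and the conjugated E-enone is the thermodynamic product.

Step 6
Reactants: 11 the E-chalcone
Product: 13 5-(benzyloxy)-2-[3-(benzyloxy)-4-(4-bromo-2-methoxyphenoxy)phenyl]-3-hydroxy-7-methoxy-4H-chromen-4-one, via trans-dihydroflavonol 12 (not isolated)
Conditions: 30% H2O2, NaOH (2 M aq), MeOH/THF, 0 °C to rt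
Reagents that add atoms: hydrogen peroxide, OO
Why: Algar–Flynn–Oyamada reaction: the phenoxide of 11 closes onto the β-carbon of the enone while alkaline hydrogen peroxide delivers oxygen to the α-carbon, and the racemic trans-dihydroflavonol 12 is oxidised on in the same medium to the flavonol, which removes both transient stereocentres.

Step 7
Reactants: 13 the 3-hydroxyflavone
Product: 14 3,5-bis(benzyloxy)-2-[3-(benzyloxy)-4-(4-bromo-2-methoxyphenoxy)phenyl]-7-methoxy-4H-chromen-4-one
Conditions: BnBr (1.3 equiv), K2CO3 (2 equiv), DMF, 50 °C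
Reagents that add atoms: benzyl bromide, BrCc1ccccc1
Why: Williamson O-benzylation of the acidic enolic 3-hydroxyl, the only free hydroxyl of 13.

Step 8
Reactants: 14 the tri-O-benzyl aryl bromide
Product: 15 3,5-bis(benzyloxy)-2-{3-(benzyloxy)-4-[2-methoxy-4-(trimethylstannyl)phenoxy]phenyl}-7-methoxy-4H-chromen-4-one
Conditions: (Me3Sn)2 (1.3 equiv), Pd(PPh3)4 (5 mol %), toluene, 110 °C
Reagents that add atoms: hexamethylditin, C[Sn](C)(C)[Sn](C)(C)C
Why: palladium-catalysed stannylation of an aryl bromide with a distannane (oxidative addition to zerovalent palladium, tin-to-palladium transfer, reductive elimination), a neutral method that leaves the chromone carbonyl alone, which halogen–metal exchange with an organomagnesium or organolithium reagent would not.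

Step 9
Reactants: 15 the aryl trimethylstannane; 16 benzyloxyacetyl chloride
Product: 17 3,5-bis(benzyloxy)-2-{3-(benzyloxy)-4-[4-(benzyloxyacetyl)-2-methoxyphenoxy]phenyl}-7-methoxy-4H-chromen-4-one
Conditions: PdCl2(PPh3)2 (5 mol %), toluene, 90 °C
Reagents that add atoms: none
Why: Stille acylation (Migita–Kosugi–Stille ketone synthesis): the acid chloride adds oxidatively to zerovalent palladium, the aryl group is transferred from tin in preference to methyl, and reductive elimination gives the aryl benzyloxymethyl ketone under neutral conditions.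

Step 10
Reactants: 17 the aryl benzyloxymethyl ketone; 4 2-iodo-1,3,5-tris(methoxymethoxy)benzene (1.5 equiv); 18 carbon monoxide
Product: 21 3-(benzyloxy)-2-(4-{2-(benzyloxy)-4-[3,5-bis(benzyloxy)-7-methoxy-4-oxo-4H-chromen-2-yl]phenoxy}-3-methoxyphenyl)-5,7-dihydroxy-4H-chromen-4-one, via tris-MOM 1,3-diketone 19 (not isolated), via trihydroxyphenyl 1,3-diketone 20 (not isolated)
Conditions: Pd(dba)2 (5 mol %), Xantphos (6 mol %), CO (1 atm), MgCl2 (2 equiv), Et3N (4 equiv), 1,4-dioxane, 80 °C; then HCl (3 M aq), MeOH, 60 °C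
Reagents that add atoms: none
Why: Proposed new method: oxidative addition of the carbon–iodine bond of 4 to zerovalent palladium and migratory insertion of CO give a 2,4,6-trialkoxybenzoyl palladium species (C4a–C4), which takes up the magnesium-chelated Z-enolate of 17 (MgCl2 and Et3N, with the ketone oxygen and the α-benzyloxy oxygen bound to magnesium) and reductively eliminates to the 1,3-diketone 19 (C3–C4). The closest known reaction type is the palladium-catalysed carbonylative α-arylation of aryl alkyl ketones with aryl iodides to 1,3-diketones, joined to the acid cyclodehydration of 2-hydroxyaryl 1,3-diketones to flavones; an α-alkoxy ketone and a doubly ortho-substituted iodide have not been combined in it. HCl in MeOH then cleaves the three MOM acetals, the freed ortho phenol of 20 adds 6-exo-trig to the ketone carbonyl that carries ring E (O1–C2), and loss of water aromatises ring F. No stereocentre is created, since the only sp3 carbon formed, C3 of the diketone, becomes sp2 in the pyranone. The step needs carbonylation ahead of direct arylation, and acylation at carbon instead of oxygen: the two ortho substituents of 4 slow direct coupling and favour CO insertion, the wide bite angle of Xantphos favours acyl–carbon reductive elimination, and the product is withdrawn as its magnesium diketonate so that it is not acylated twice. Regiochemistry is not at stake, because 17 has a single enolisable position (the flavone of unit 1 has none) and the two ortho oxygens of ring D are equivalent.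

Step 11
Reactants: 21 the tetra-O-benzyl biflavonol
Product: 22 2-(4-{4-[3,5-dihydroxy-7-methoxy-4-oxo-4H-chromen-2-yl]-2-hydroxyphenoxy}-3-methoxyphenyl)-3,5,7-trihydroxy-4H-chromen-4-one (target)
Conditions: H2 (1 atm), 10% Pd/C, THF/MeOH, rt
Reagents that add atoms: none
Why: catalytic hydrogenolysis of the four benzyl ethers over palladium on carbon; the diaryl ether, the two methyl ethers and the pyranone double bonds of the flavonols are not reduced at atmospheric pressure and room temperature.

**Compound list**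

1 | phloroglucinol (benzene-1,3,5-triol) | Oc1cc(O)cc(O)c1 | starting material
2 | 1,3,5-tris(methoxymethoxy)benzene | COCOc1cc(OCOC)cc(OCOC)c1 | intermediate
3 | [2,4,6-tris(methoxymethoxy)phenyl]lithium | [Li]c1c(OCOC)cc(OCOC)cc1OCOC | intermediate (not isolated)
4 | 2-iodo-1,3,5-tris(methoxymethoxy)benzene | COCOc1cc(OCOC)c(I)c(OCOC)c1 | intermediate
5 | 4-bromo-2-methoxyphenol | COc1cc(Br)ccc1O | starting material
6 | 3-(benzyloxy)-4-fluorobenzaldehyde | O=Cc1ccc(F)c(OCc2ccccc2)c1 | starting material
7 | 3-(benzyloxy)-4-(4-bromo-2-methoxyphenoxy)benzaldehyde | O=Cc1ccc(Oc2ccc(Br)cc2OC)c(OCc2ccccc2)c1 | intermediate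
8 | 1-(2,6-dihydroxy-4-methoxyphenyl)ethan-1-one | COc1cc(O)c(C(C)=O)c(O)c1 | starting material
9 | 1-[2-(benzyloxy)-6-hydroxy-4-methoxyphenyl]ethan-1-one | COc1cc(O)c(C(C)=O)c(OCc2ccccc2)c1 | intermediate
10 | 1-[2-(benzyloxy)-6-hydroxy-4-methoxyphenyl]-3-[3-(benzyloxy)-4-(4-bromo-2-methoxyphenoxy)phenyl]-3-hydroxypropan-1-one (racemic aldol adduct) | COc1cc(O)c(C(=O)CC(O)c2ccc(Oc3ccc(Br)cc3OC)c(OCc3ccccc3)c2)c(OCc2ccccc2)c1 | intermediate (not isolated)
11 | (E)-1-[2-(benzyloxy)-6-hydroxy-4-methoxyphenyl]-3-[3-(benzyloxy)-4-(4-bromo-2-methoxyphenoxy)phenyl]prop-2-en-1-one | COc1cc(O)c(C(=O)/C=C/c2ccc(Oc3ccc(Br)cc3OC)c(OCc3ccccc3)c2)c(OCc2ccccc2)c1 | intermediate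
12 | rac-(2R,3R)-5-(benzyloxy)-2-[3-(benzyloxy)-4-(4-bromo-2-methoxyphenoxy)phenyl]-3-hydroxy-7-methoxy-2,3-dihydro-4H-chromen-4-one (trans; racemic, one enantiomer drawn) | COc1cc(OCc2ccccc2)c2c(c1)O[C@H](c1ccc(Oc3ccc(Br)cc3OC)c(OCc3ccccc3)c1)[C@@H](O)C2=O | intermediate (not isolated)
13 | 5-(benzyloxy)-2-[3-(benzyloxy)-4-(4-bromo-2-methoxyphenoxy)phenyl]-3-hydroxy-7-methoxy-4H-chromen-4-one | COc1cc(OCc2ccccc2)c2c(=O)c(O)c(-c3ccc(Oc4ccc(Br)cc4OC)c(OCc4ccccc4)c3)oc2c1 | intermediate
14 | 3,5-bis(benzyloxy)-2-[3-(benzyloxy)-4-(4-bromo-2-methoxyphenoxy)phenyl]-7-methoxy-4H-chromen-4-one | COc1cc(OCc2ccccc2)c2c(=O)c(OCc3ccccc3)c(-c3ccc(Oc4ccc(Br)cc4OC)c(OCc4ccccc4)c3)oc2c1 | intermediate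
15 | 3,5-bis(benzyloxy)-2-{3-(benzyloxy)-4-[2-methoxy-4-(trimethylstannyl)phenoxy]phenyl}-7-methoxy-4H-chromen-4-one | COc1cc(OCc2ccccc2)c2c(=O)c(OCc3ccccc3)c(-c3ccc(Oc4ccc([Sn](C)(C)C)cc4OC)c(OCc4ccccc4)c3)oc2c1 | intermediate
16 | benzyloxyacetyl chloride | O=C(Cl)COCc1ccccc1 | starting material
17 | 3,5-bis(benzyloxy)-2-{3-(benzyloxy)-4-[4-(benzyloxyacetyl)-2-methoxyphenoxy]phenyl}-7-methoxy-4H-chromen-4-one | COc1cc(OCc2ccccc2)c2c(=O)c(OCc3ccccc3)c(-c3ccc(Oc4ccc(C(=O)COCc5ccccc5)cc4OC)c(OCc4ccccc4)c3)oc2c1 | intermediate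
18 | carbon monoxide | [C-]#[O+] | starting material
19 | 2-(benzyloxy)-1-{4-[2-(benzyloxy)-4-(3,5-bis(benzyloxy)-7-methoxy-4-oxo-4H-chromen-2-yl)phenoxy]-3-methoxyphenyl}-3-[2,4,6-tris(methoxymethoxy)phenyl]propane-1,3-dione (racemic, configurationally labile at C2) | COc1cc(OCc2ccccc2)c2c(=O)c(OCc3ccccc3)c(-c3ccc(Oc4ccc(C(=O)C(OCc5ccccc5)C(=O)c5c(OCOC)cc(OCOC)cc5OCOC)cc4OC)c(OCc4ccccc4)c3)oc2c1 | intermediate (not isolated)
20 | 2-(benzyloxy)-1-{4-[2-(benzyloxy)-4-(3,5-bis(benzyloxy)-7-methoxy-4-oxo-4H-chromen-2-yl)phenoxy]-3-methoxyphenyl}-3-(2,4,6-trihydroxyphenyl)propane-1,3-dione (racemic, configurationally labile at C2) | COc1cc(OCc2ccccc2)c2c(=O)c(OCc3ccccc3)c(-c3ccc(Oc4ccc(C(=O)C(OCc5ccccc5)C(=O)c5c(O)cc(O)cc5O)cc4OC)c(OCc4ccccc4)c3)oc2c1 | intermediate (not isolated)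
21 | 3-(benzyloxy)-2-(4-{2-(benzyloxy)-4-[3,5-bis(benzyloxy)-7-methoxy-4-oxo-4H-chromen-2-yl]phenoxy}-3-methoxyphenyl)-5,7-dihydroxy-4H-chromen-4-one (tetra-O-benzyl target) | COc1cc(OCc2ccccc2)c2c(=O)c(OCc3ccccc3)c(-c3ccc(Oc4ccc(-c5oc6cc(O)cc(O)c6c(=O)c5OCc5ccccc5)cc4OC)c(OCc4ccccc4)c3)oc2c1 | intermediate
22 | 2-(4-{4-[3,5-dihydroxy-7-methoxy-4-oxo-4H-chromen-2-yl]-2-hydroxyphenoxy}-3-methoxyphenyl)-3,5,7-trihydroxy-4H-chromen-4-one | COc1cc(O)c2c(=O)c(O)c(-c3ccc(Oc4ccc(-c5oc6cc(O)cc(O)c6c(=O)c5O)cc4OC)c(O)c3)oc2c1 | target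

**Step count**

Total: 11 steps. Longest linear sequence: 8 steps (3, 5, 6, 7, 8, 9, 10, 11).

**Steps most likely to fail**

1. Step 10 (bears the label). The aroyl palladium intermediate is flanked by two ortho MOM ethers and may be captured slowly by the chelated α-alkoxy enolate. Hydrodeiodination of 4, coupling without CO uptake, or acylation of the enolate at oxygen could then take over.
Fallback, known chemistry (Claisen-type C-acylation of a lithium ketone enolate with an N-acylimidazole, then the usual acid cyclodehydration): it sets out from 2 and 17. Aryllithium 3, made from 2 as in step 2, is quenched with CO2 instead of iodine and the mixture is acidified briefly with cold dilute HCl to give 2,4,6-tris(methoxymethoxy)benzoic acid F1. Carbonyldiimidazole in THF at rt converts it into the acyl imidazolide F2. Ketone 17 is deprotonated with LiN(SiMe3)2 (2.2 equiv, THF, −78 °C) and treated with F2, which should give the diketone 19. The fallback comes back to the route at 19, which is taken through the acid stage of step 10 to 21.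

2. Step 6. The 6'-benzyloxy group twists the enone, so that five-membered closure through the α-carbon can compete with the six-membered closure and lower the amount of flavonol.
Fallback: it sets out from 11. Heating with I2 (10 mol %) in DMSO at 120 °C should give, by oxidative cyclisation, the flavone F3. Dimethyldioxirane in acetone/CH2Cl2 at 0 °C should epoxidise its C2–C3 double bond to the 2,3-epoxide F4, which a catalytic amount of p-toluenesulfonic acid in CH2Cl2 isomerises to the 3-hydroxyflavone. The fallback comes back to the route at 13.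

3. Step 9. Traces of HCl from the acid chloride can protodestannylate the electron-rich arylstannane, and the α-alkoxyacyl palladium intermediate can lose CO before the aryl group is transferred.
Fallback: it sets out from 14 and avoids both tin-to-acyl steps. Stille coupling of 14 with tributyl(1-ethoxyvinyl)stannane (Pd(PPh3)4, toluene, 100 °C) should give the α-ethoxystyrene F5. Dihydroxylation of the enol ether (OsO4 cat., N-methylmorpholine N-oxide, acetone/H2O, rt) and collapse of the hemiketal should give the α-hydroxy ketone F6. Benzyl 2,2,2-trichloroacetimidate with TfOH (cat.) in CH2Cl2/cyclohexane at rt benzylates the primary hydroxyl without base. The fallback comes back to the route at 17.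

**Further compounds**

F1 | step 10 | 2,4,6-tris(methoxymethoxy)benzoic acid | COCOc1cc(OCOC)c(C(=O)O)c(OCOC)c1
F2 | step 10 | (1H-imidazol-1-yl)[2,4,6-tris(methoxymethoxy)phenyl]methanone | COCOc1cc(OCOC)c(C(=O)n2ccnc2)c(OCOC)c1
F3 | step 6 | 5-(benzyloxy)-2-[3-(benzyloxy)-4-(4-bromo-2-methoxyphenoxy)phenyl]-7-methoxy-4H-chromen-4-one | COc1cc(OCc2ccccc2)c2c(=O)cc(-c3ccc(Oc4ccc(Br)cc4OC)c(OCc4ccccc4)c3)oc2c1
F4 | step 6 | 5-(benzyloxy)-2-[3-(benzyloxy)-4-(4-bromo-2-methoxyphenoxy)phenyl]-2,3-epoxy-7-methoxy-2,3-dihydro-4H-chromen-4-one (racemic, cis-fused oxirane, one enantiomer drawn) | COc1cc(OCc2ccccc2)c2c(c1)O[C@]1(c3ccc(Oc4ccc(Br)cc4OC)c(OCc4ccccc4)c3)O[C@@H]1C2=O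
F5 | step 9 | 3,5-bis(benzyloxy)-2-{3-(benzyloxy)-4-[4-(1-ethoxyvinyl)-2-methoxyphenoxy]phenyl}-7-methoxy-4H-chromen-4-one | COc1cc(OCc2ccccc2)c2c(=O)c(OCc3ccccc3)c(-c3ccc(Oc4ccc(C(=C)OCC)cc4OC)c(OCc4ccccc4)c3)oc2c1
F6 | step 9 | 3,5-bis(benzyloxy)-2-{3-(benzyloxy)-4-[4-(hydroxyacetyl)-2-methoxyphenoxy]phenyl}-7-methoxy-4H-chromen-4-one | COc1cc(OCc2ccccc2)c2c(=O)c(OCc3ccccc3)c(-c3ccc(Oc4ccc(C(=O)CO)cc4OC)c(OCc4ccccc4)c3)oc2c1
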